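**Retrosynthetic overview**
1. Last bond: ring A–CH2–ring B, by Michael addition of a ring B–ring C dimer to the ortho-quinone methide generated in the flask from aspidinol (ring A) and an iminium salt.
2. Key bond: ring B–CH2–ring C. The formyl carbon of a benzyl-protected ring B aldehyde is used as a benzyl carbanion (N–H hydrazone, loss of N2) and joined under nickel catalysis to the C–Br carbon of a ring C bromide. Both carbons are electrophiles in their parent forms.
3. The ring C bromide and aspidinol both come from butanoyl-methylphloroglucinol by regioselective O-alkylation; the ring B aldehyde comes from phloroacetophenone by Vilsmeier formylation.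
4. No ring is constructed: the three aromatic rings are bought as phloroglucinols and only joined, ring C to ring B first, ring A last. Benzyl ethers are the only protecting groups and fall in one hydrogenolysis.

Assumption: the target has no stereocentre and no stereogenic double bond, so it is achiral and no enantiocontrol is needed.

Ring A is the butanoyl ring with methoxy para to the ketone, ring B the central acetyl ring, ring C the butanoyl ring with methoxy ortho to the ketone.

**Route**

Step 1
Reactants: 1 2-methylphloroglucinol (2-methylbenzene-1,3,5-triol); 2 butanoyl chloride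
Product: 3 1-(2,4,6-trihydroxy-3-methylphenyl)butan-1-one
Conditions: AlCl3 (3 equiv), PhNO2/CH2Cl2, 0 °C to 45 °C; aq. HCl work-up
Reagents that add atoms: none
Why: Friedel–Crafts C-acylation of the electron-rich triol at one of its two equivalent free ring positions; the aryl ketone formed is deactivated toward a second acylation.

Step 2
Reactants: 3 1-(2,4,6-trihydroxy-3-methylphenyl)butan-1-one
Product: 5 1-[4,6-bis(benzyloxy)-2-methoxy-3-methylphenyl]butan-1-one, via dibenzyl ether 4 (not isolated)
Conditions: BnBr (2.05 equiv), K2CO3 (4 equiv), DMF, rt to 40 °C; then MeI (3 equiv), 60 °C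
Reagents that add atoms: benzyl bromide, BrCc1ccccc1; iodomethane, CI
Why: Two-stage Williamson O-alkylation: benzyl bromide takes the free para hydroxyl and the less hindered ortho hydroxyl, while the hydroxyl wedged between the C-methyl and the chelating butanoyl group reacts last and is capped by iodomethane, which fixes the oxygen pattern of ring C.

Step 3
Reactants: 5 1-[4,6-bis(benzyloxy)-2-methoxy-3-methylphenyl]butan-1-one
Product: 6 1-[2,4-bis(benzyloxy)-3-bromo-6-methoxy-5-methylphenyl]butan-1-one
Conditions: NBS (1.05 equiv), MeCN, 0 °C to rt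
Reagents that add atoms: N-bromosuccinimide, O=C1CCC(=O)N1Br
Why: Electrophilic aromatic bromination at the only free ring position (two ortho benzyloxy groups, para methoxy), far faster than ketone α-bromination; it turns the natively nucleophilic ring carbon into a carbon electrophile.

Step 4
Reactants: 7 phloroacetophenone (1-(2,4,6-trihydroxyphenyl)ethan-1-one)
Product: 9 3-acetyl-2,4,6-trihydroxybenzaldehyde, via iminium chloride 8 (not isolated)
Conditions: POCl3 (1.2 equiv), DMF (1.5 equiv), EtOAc, 0 °C to rt; then H2O, 60 °C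
Reagents that add atoms: N,N-dimethylformamide, CN(C)C=O; water, O
Why: Vilsmeier–Haack formylation at one of two equivalent free positions; the first formyl group deactivates the ring, so mono-formylation is clean.

Step 5
Reactants: 9 3-acetyl-2,4,6-trihydroxybenzaldehyde
Product: 10 3-acetyl-2,4,6-tris(benzyloxy)benzaldehyde
Conditions: BnBr (3.6 equiv), K2CO3 (5 equiv), Bu4NI (cat.), DMF, 70 °C
Reagents that add atoms: benzyl bromide, BrCc1ccccc1
Why: Exhaustive Williamson O-benzylation under forcing conditions breaks all three carbonyl chelates and removes every acidic proton and chelating phenol that would poison the nickel coupling.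

Step 6
Reactants: 10 3-acetyl-2,4,6-tris(benzyloxy)benzaldehyde; 6 1-[2,4-bis(benzyloxy)-3-bromo-6-methoxy-5-methylphenyl]butan-1-one
Product: 12 1-[3-[[3-acetyl-2,4,6-tris(benzyloxy)phenyl]methyl]-2,4-bis(benzyloxy)-6-methoxy-5-methylphenyl]butan-1-one, via hydrazone 11 (not isolated)
Conditions: N2H4·H2O (1.1 equiv), THF, rt, 1 h; then 6 (1.0 equiv), Ni(cod)2 (10 mol %), PMe3 (40 mol %), DBU (2 equiv), THF, 80 °C
Reagents that add atoms: none
Why: Nickel-catalysed denitrogenative cross-coupling of an N–H aldehyde hydrazone with an aryl bromide (carbonyl umpolung): the C–Br bond of 6 adds to zerovalent nickel, the deprotonated hydrazone 11 binds and loses N2 in a Wolff–Kishner-type step so that the former formyl carbon becomes a nickel-bound benzyl carbanion, and reductive elimination gives the diarylmethane; the two doubly ortho-substituted ketones are too hindered to condense with hydrazine at rt.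

Step 7
Reactants: 12 1-[3-[[3-acetyl-2,4,6-tris(benzyloxy)phenyl]methyl]-2,4-bis(benzyloxy)-6-methoxy-5-methylphenyl]butan-1-one
Product: 13 1-[3-[(3-acetyl-2,4,6-trihydroxyphenyl)methyl]-2,4-dihydroxy-6-methoxy-5-methylphenyl]butan-1-one
Conditions: H2 (1 atm), 10% Pd/C, EtOAc/MeOH, rt
Reagents that add atoms: none
Why: Catalytic hydrogenolysis of the five benzyl ethers under neutral conditions leaves the chelated aryl ketones, the aryl methyl ether and the diarylmethane bridge intact and avoids acid- or base-induced bridge scrambling.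

Step 8
Reactants: 3 1-(2,4,6-trihydroxy-3-methylphenyl)butan-1-one
Product: 14 aspidinol (1-(2,6-dihydroxy-4-methoxy-3-methylphenyl)butan-1-one)
Conditions: Me2SO4 (1.0 equiv), K2CO3 (1.1 equiv), acetone, rt to 40 °C
Reagents that add atoms: dimethyl sulfate, COS(=O)(=O)OC
Why: Selective Williamson O-methylation of the most acidic, non-chelated hydroxyl para to the ketone; the two ortho hydroxyls are held back by hydrogen bonding to the carbonyl.

Step 9
Reactants: 14 aspidinol (1-(2,6-dihydroxy-4-methoxy-3-methylphenyl)butan-1-one); 13 1-[3-[(3-acetyl-2,4,6-trihydroxyphenyl)methyl]-2,4-dihydroxy-6-methoxy-5-methylphenyl]butan-1-one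
Product: 17 1-[3-[[3-acetyl-5-[(3-butanoyl-2,6-dihydroxy-4-methoxy-5-methylphenyl)methyl]-2,4,6-trihydroxyphenyl]methyl]-2,6-dihydroxy-4-methoxy-5-methylphenyl]butan-1-one (the target), via Mannich base 15 (not isolated), via ortho-quinone methide 16 (not isolated)
Conditions: [CH2=NMe2]I (1.0 equiv), Et3N (1.0 equiv), MeCN, rt, 2 h; then 13 (0.9 equiv), 80 °C
Reagents that add atoms: N,N-dimethylmethyleneiminium iodide, C=[N+](C)C.[I-]
Why: Mannich aminomethylation of the only free ring position of 14, thermal loss of dimethylamine to the ortho-quinone methide 16, and Michael addition of the only free ring carbon of 13 (ring B, between two hydroxyls); 14 is fully consumed before 13 is added, so no symmetrical dimer of 14 can form.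

**Compound list**
1 | 2-methylphloroglucinol (2-methylbenzene-1,3,5-triol) | Cc1c(O)cc(O)cc1O | starting material
2 | butanoyl chloride | CCCC(=O)Cl | starting material
3 | 1-(2,4,6-trihydroxy-3-methylphenyl)butan-1-one | CCCC(=O)c1c(O)cc(O)c(C)c1O | intermediate
4 | 1-[4,6-bis(benzyloxy)-2-hydroxy-3-methylphenyl]butan-1-one | CCCC(=O)c1c(O)c(C)c(OCc2ccccc2)cc1OCc1ccccc1 | intermediate
5 | 1-[4,6-bis(benzyloxy)-2-methoxy-3-methylphenyl]butan-1-one | CCCC(=O)c1c(OC)c(C)c(OCc2ccccc2)cc1OCc1ccccc1 | intermediate
6 | 1-[2,4-bis(benzyloxy)-3-bromo-6-methoxy-5-methylphenyl]butan-1-one | CCCC(=O)c1c(OC)c(C)c(OCc2ccccc2)c(Br)c1OCc1ccccc1 | intermediate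
7 | phloroacetophenone (1-(2,4,6-trihydroxyphenyl)ethan-1-one) | CC(=O)c1c(O)cc(O)cc1O | starting material
8 | N-[(3-acetyl-2,4,6-trihydroxyphenyl)methylidene]-N-methylmethanaminium chloride | CC(=O)c1c(O)cc(O)c(C=[N+](C)C)c1O.[Cl-] | intermediate
9 | 3-acetyl-2,4,6-trihydroxybenzaldehyde | CC(=O)c1c(O)cc(O)c(C=O)c1O | intermediate
10 | 3-acetyl-2,4,6-tris(benzyloxy)benzaldehyde | CC(=O)c1c(OCc2ccccc2)cc(OCc2ccccc2)c(C=O)c1OCc1ccccc1 | intermediate
11 | 1-[2,4,6-tris(benzyloxy)-3-[(E)-hydrazinylidenemethyl]phenyl]ethan-1-one | CC(=O)c1c(OCc2ccccc2)cc(OCc2ccccc2)c(/C=N/N)c1OCc1ccccc1 | intermediate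
12 | 1-[3-[[3-acetyl-2,4,6-tris(benzyloxy)phenyl]methyl]-2,4-bis(benzyloxy)-6-methoxy-5-methylphenyl]butan-1-one | CC(=O)c1c(OCc2ccccc2)cc(OCc2ccccc2)c(Cc2c(OCc3ccccc3)c(C)c(OC)c(C(=O)CCC)c2OCc2ccccc2)c1OCc1ccccc1 | intermediate
13 | 1-[3-[(3-acetyl-2,4,6-trihydroxyphenyl)methyl]-2,4-dihydroxy-6-methoxy-5-methylphenyl]butan-1-one | CC(=O)c1c(O)cc(O)c(Cc2c(O)c(C)c(OC)c(C(=O)CCC)c2O)c1O | intermediate
14 | aspidinol (1-(2,6-dihydroxy-4-methoxy-3-methylphenyl)butan-1-one) | CCCC(=O)c1c(O)cc(OC)c(C)c1O | intermediate
15 | 1-[3-[(dimethylamino)methyl]-2,6-dihydroxy-4-methoxy-5-methylphenyl]butan-1-one | CCCC(=O)c1c(O)c(CN(C)C)c(OC)c(C)c1O | intermediate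
16 | 2-butanoyl-3-hydroxy-5-methoxy-4-methyl-6-methylidenecyclohexa-2,4-dien-1-one | CCCC(=O)C1=C(O)C(C)=C(OC)C(=C)C1=O | intermediate
17 | CNP0184345.0, 1-[3-[[3-acetyl-5-[(3-butanoyl-2,6-dihydroxy-4-methoxy-5-methylphenyl)methyl]-2,4,6-trihydroxyphenyl]methyl]-2,6-dihydroxy-4-methoxy-5-methylphenyl]butan-1-one | CCCC(=O)c1c(O)c(C)c(OC)c(Cc2c(O)c(Cc3c(O)c(C)c(OC)c(C(=O)CCC)c3O)c(O)c(C(C)=O)c2O)c1O | target

**Summary**
Total step count: 9. Longest linear sequence: 6 steps (steps 1, 2, 3, 6, 7, 9, from compound 1).

Steps most likely to fail: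

Step 6 (key coupling). The product is a diarylmethane with four ortho oxygen substituents, and the coupling has not been shown on partners this hindered. Azine formation or Wolff–Kishner reduction of 11 to the methylarene can compete. Fallback: set out from 10 and make the benzylic carbon a zinc nucleophile instead. NaBH4 (MeOH/THF, 0 °C) reduces only the aldehyde to 1-[2,4,6-tris(benzyloxy)-3-(hydroxymethyl)phenyl]ethan-1-one F1. SOCl2 (CH2Cl2, 0 °C) gives 1-[2,4,6-tris(benzyloxy)-3-(chloromethyl)phenyl]ethan-1-one F2. Zn dust with LiCl in THF at rt inserts to give [[3-acetyl-2,4,6-tris(benzyloxy)phenyl]methyl]zinc chloride F3, which tolerates the hindered ketone. Negishi coupling of F3 with 6 (Pd(OAc)2 2 mol %, SPhos 4 mol %, THF, 50 °C) comes back to the route at 12.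

Step 2 (regioselective dibenzylation then methylation). The selectivity between the two ortho hydroxyls rests on sterics and chelation and is an expectation, not a demonstrated result; the isomer benzylated next to the C-methyl group, the tribenzyl ether and C-benzylated material are the likely by-products and must be removed by chromatography. Fallback: set out from 3 and control the regiochemistry by deprotection instead of alkylation. Exhaustive benzylation (BnBr, Cs2CO3, DMF, 70 °C) gives 1-[2,4,6-tris(benzyloxy)-3-methylphenyl]butan-1-one F4. MgBr2·OEt2 (toluene/Et2O, 80 °C) then cleaves one ortho benzyl ether by chelation to the ketone; the ether squeezed between the butanoyl and C-methyl groups should go first for strain relief. This gives 4, now isolated and checked by NOE, where the fallback comes back to the route; methylation (MeI, K2CO3, DMF, 60 °C) leads on to 5.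

Step 9 (final union). Thermal release of 16 from 15 may be sluggish, and warm amine can scramble methylene bridges of phloroglucinols by retro-Michael exchange. Fallback: set out from 13 and reverse the roles of the partners. [CH2=NMe2]I/Et3N in MeCN aminomethylates the only free ring position of 13 to give 1-[3-[[3-acetyl-5-[(dimethylamino)methyl]-2,4,6-trihydroxyphenyl]methyl]-2,4-dihydroxy-6-methoxy-5-methylphenyl]butan-1-one F5. Heating F5 with 14 (3 equiv) in 1,4-dioxane at 100 °C releases the more readily formed ring B quinone methide 4-acetyl-2-[(3-butanoyl-2,6-dihydroxy-4-methoxy-5-methylphenyl)methyl]-3,5-dihydroxy-6-methylidenecyclohexa-2,4-dien-1-one F6 (not isolated), which is trapped by the free ring position of 14. This comes back to the route at 17; excess 14 is recovered.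

**Further compounds**
F1 | step 6 | 1-[2,4,6-tris(benzyloxy)-3-(hydroxymethyl)phenyl]ethan-1-one | CC(=O)c1c(OCc2ccccc2)cc(OCc2ccccc2)c(CO)c1OCc1ccccc1
F2 | step 6 | 1-[2,4,6-tris(benzyloxy)-3-(chloromethyl)phenyl]ethan-1-one | CC(=O)c1c(OCc2ccccc2)cc(OCc2ccccc2)c(CCl)c1OCc1ccccc1
F3 | step 6 | [[3-acetyl-2,4,6-tris(benzyloxy)phenyl]methyl]zinc chloride | CC(=O)c1c(OCc2ccccc2)cc(OCc2ccccc2)c(C[Zn]Cl)c1OCc1ccccc1
F4 | step 2 | 1-[2,4,6-tris(benzyloxy)-3-methylphenyl]butan-1-one | CCCC(=O)c1c(OCc2ccccc2)c(C)c(OCc2ccccc2)cc1OCc1ccccc1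
F5 | step 9 | 1-[3-[[3-acetyl-5-[(dimethylamino)methyl]-2,4,6-trihydroxyphenyl]methyl]-2,4-dihydroxy-6-methoxy-5-methylphenyl]butan-1-one | CC(=O)c1c(O)c(CN(C)C)c(O)c(Cc2c(O)c(C)c(OC)c(C(=O)CCC)c2O)c1O
F6 | step 9 | 4-acetyl-2-[(3-butanoyl-2,6-dihydroxy-4-methoxy-5-methylphenyl)methyl]-3,5-dihydroxy-6-methylidenecyclohexa-2,4-dien-1-one | CC(=O)C1=C(O)C(=C)C(=O)C(Cc2c(O)c(C)c(OC)c(C(=O)CCC)c2O)=C1O
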